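The numbers in the tables were computed on assumed constants; noise was put on by code.

The dusk run holds twice the catalyst of the autumn run and is otherwise charged alike, yet at 4.9 min it has turned 73.7% of its substrate into target against 56.1% in the autumn run.

| setting | autumn | noon | spring | dusk | summer |
|---|---|---|---|---|---|
| substrate | 0.0800 M | 0.0480 M | 0.0400 M | 0.0800 M | 0.0800 M |
| reagent | 0.200 M | 0.168 M | 0.200 M | 0.200 M | 0.200 M |
| catalyst | 1.60 × 10⁻⁴ M | 1.60 × 10⁻⁴ M | 1.60 × 10⁻⁴ M | 3.20 × 10⁻⁴ M | 7.40 × 10⁻⁴ M |
| time |  |  |  |  | 4.9 min |

| run | time / min | [target] / M |
|---|---|---|
| autumn run | 0.61 | 0.0077 |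
| autumn run | 1.2 | 0.0162 |
| autumn run | 1.8 | 0.0220 |
| autumn run | 2.5 | 0.0269 |
| autumn run | 3.1 | 0.0335 |
| autumn run | 3.7 | 0.0365 |
| autumn run | 4.3 | 0.0425 |
| autumn run | 4.9 | 0.0449 |
| noon run | 0.61 | 0.0052 |
| noon run | 1.2 | 0.0074 |
| noon run | 1.8 | 0.0130 |
| noon run | 2.5 | 0.0171 |
| noon run | 3.1 | 0.0200 |
| noon run | 3.7 | 0.0230 |
| noon run | 4.3 | 0.0249 |
| noon run | 4.9 | 0.0265 |
| spring run | 0.61 | 0.0053 |
| spring run | 1.2 | 0.0079 |
| spring run | 1.8 | 0.0103 |
| spring run | 2.5 | 0.0148 |
| spring run | 3.1 | 0.0157 |
| spring run | 3.7 | 0.0203 |
| spring run | 4.3 | 0.0212 |
| spring run | 4.9 | 0.0250 |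
| dusk run | 0.61 | 0.0126 |
| dusk run | 1.2 | 0.0232 |
| dusk run | 1.8 | 0.0311 |
| dusk run | 2.5 | 0.0391 |
| dusk run | 3.1 | 0.0478 |
| dusk run | 3.7 | 0.0510 |
| dusk run | 4.3 | 0.0557 |
| dusk run | 4.9 | 0.0590 |

(each reading ± 0.001 M)

- Overall: substrate + reagent -> target, with catalyst as catalyst.
- Constant volume, constant temperature.
- Readings of a species count what is bound in complexes too.
- "The second partner" is reagent.
- An order is taken over about fifteen percent of the charge, up and down.

1. order of the initial rate in [substrate], near the charge of the autumn run, the rate being that where two percent of its substrate are target (one fixed amount of target, the same in the runs compared)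
2. order of the initial rate in [reagent], near the charge of the autumn run, the rate being that where two percent of its substrate are target
3. the noon run starts with 0.0320 M less of substrate and of reagent than the autumn run, and with no target. Compared where both hold the same amount of substrate, once fifteen percent of what the noon run was charged with has turned into target, is the noon run faster, slower or alike (within a tenth)?
4. target in the summer run at 4.9 min, as a share of the substrate charged

Substrate is the limiting reagent here, charged at less than the reagent in every run, so each run is measured by the fraction x of its substrate charge turned into target. Treated as pseudo-first-order in substrate, a run has a progress ln(1/(1 − x)) that grows in step with time. The autumn readings support this: progress divided by time reads 0.164 /min at 2.5 min and 0.168 /min at 4.9 min.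

Dividing one run's progress by the other's at the same time removes time:

autumn progress = 0.824
dusk progress = 1.34
gain = dusk progress / autumn progress = 1.62

A rate made of one part proportional to the catalyst and one part without it gains 2 minus that second share when the catalyst doubles. This gives the catalyst-free share, the part of the autumn rate that does not scale with the catalyst:

catalyst-free share = 2 − gain = 0.376

This is a reading and carries the scatter of the readings. The gain of the dusk run reads less than 2; on this reading, the catalyst-free part stays the same while the other part doubles.

My reckoning carries this to the summer run, which has 2.31 times the catalyst of the dusk run: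

rate relative to autumn = share + (1 − share) × 4.62 = 3.26
summer progress = 2.69
x = 93.2%

The forecast, noting “Doubling the catalyst raises the rate only 1.64-fold”, gives 89% for the summer run (range 83% to 94%), less than this reckoning, with orders 0.76 in substrate and 0.5 in reagent, and the noon run alike.

The summer run gives 93.4%, with orders 0.82 in substrate and 0.50 in reagent, and the noon run is alike at a ratio of 1.0.

    catalyst + substrate ⇌ catalyst-substrate complex, settled at all times (4.240 /M)
    catalyst-substrate complex + reagent → target + catalyst (3030 /M/min)
    substrate + reagent ⇌ idle substrate-reagent adduct, settled at all times (10.80 /M)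
    substrate + reagent → target (1.158 /M/min)

The step substrate + reagent → target needs no catalyst, and its passing moves the readings by 7.0 in units of the scatter, root mean square. By the reckoning above, the catalyst-free share is 11.5% of the summer rate. The autumn run had turned half of its charge into target at 4.07 min; divided by two minus the catalyst-free share, that gives 2.51 min, and the dusk run reached half at 2.52 min.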